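**Retrosynthetic overview**

1. Target 9 ⇐ acid hydrolysis of the 6,9-enol ether prostacyclin (the C6 ketone sits 1,4 to O9, so it is a masked tetrahydrofuran enol ether) ⇐ iodoetherification and dehydroiodination of the 5Z-alkene of prostaglandin F2α methyl ester 5.
2. Prostaglandin F2α 4 ⇐ reductive opening of the O–O bridge of prostaglandin H2 3 ⇐ arachidonic acid 1 and two O2, by a fatty-acid cyclooxygenase (prostaglandin-endoperoxide synthase), which makes the C8–C12 bond.
3. Enabling feature: the C8–C12 bond lies in a cyclopentane whose C9 and C11 carry cis oxygens 1,3 to each other and whose C12 carries the E-C13=C14–C15(OH) allylic alcohol. This is the pattern left when one O2 bridges C9 and C11 as a 2,3-dioxabicyclo[2.2.1]heptane, the C8 radical closes onto C12 of an all-Z skipped polyene, and a second O2 ends the allyl radical at C15.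
4. Ring order: 1,2-dioxolane and cyclopentane together in step 1; dioxolane opened in step 2; a temporary tetrahydrofuran (O9–C6) closed in step 4 and opened again in step 5.

Key step: step 1

Remark: 9 equilibrates in solution with its cyclic 6,9-hemiketals; the open γ-hydroxy ketone drawn for the target is taken as the compound to be made, and arachidonic acid and ovine COX-1 are taken as commercial.

**Route**

Step 1
Reactants: 1 arachidonic acid ((5Z,8Z,11Z,14Z)-icosa-5,8,11,14-tetraenoic acid)
Product: 3 prostaglandin H2, via prostaglandin G2 2 (not isolated)
Conditions: ovine COX-1 (prostaglandin-endoperoxide synthase, EC 1.14.99.1), hematin C34H33FeN4O5 (cat.), hydroquinone (1.2 equiv), O2-saturated Tris-HCl buffer pH 8.0, 25 °C, 2 min; then pH 3.5, cold Et2O extraction, SiO2 at −20 °C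
Reagents that add atoms: dioxygen O=O
Why: The tyrosyl radical of the enzyme (Tyr385) removes the pro-S hydrogen of the doubly allylic C13, O2 adds to C11 of the pentadienyl radical from the opposite face, the C11 peroxyl radical attacks C9 of the 8Z-alkene, the C8 radical so formed attacks C12 of the 12E,14Z-diene and makes the C8–C12 bond, and the C13–C15 allyl radical takes a second O2 at C15 to give hydroperoxide 2, which the peroxidase site of the same protein reduces to alcohol 3 at the expense of hydroquinone. This is the native reaction of fatty-acid cyclooxygenases on their native substrate, and its closest small-molecule relative is the radical-chain peroxyl cyclisation of polyunsaturated fatty acid hydroperoxides. Two rings close, both 5-exo-trig: the 1,2-dioxolane by O–C9 bond formation and the cyclopentane by C8–C12 bond formation, which together make the 2,3-dioxabicyclo[2.2.1]heptane. The new stereocentres C8 (R), C9 (S), C11 (R), C12 (R) and C15 (S) and the 13E geometry are all set by the chiral active-site channel acting on an achiral chain, the cis relation of O9 and O11 being enforced in addition by the C10-bridged bicycle. The selectivity needed is the trans relation of the two side chains across the new bond (untemplated peroxyl cyclisations favour the cis pattern) and hydrogen abstraction at C13 only; the protein secures both, and on the substrate side the free C1 carboxylate (the anchor to Arg120, hence the acid and not an ester) and the all-Z skipped 8,11,14-triene, which puts C13–H between two alkenes and C9 five atoms from the C11 peroxyl oxygen, are what it needs.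

Step 2
Reactants: 3 prostaglandin H2
Product: 4 prostaglandin F2α
Conditions: PPh3 (1.2 equiv), Et2O/THF/H2O, −20 °C to rt
Reagents that add atoms: none
Why: Phosphine reduction of a dialkyl peroxide: PPh3 inserts into the O–O bond and the cyclic dialkoxyphosphorane is hydrolysed at phosphorus, so both C–O bonds stay intact and the cis-9α,11α-diol should be released with retention at C9 and C11, no stereocentre being created.

Step 3
Reactants: 4 prostaglandin F2α
Product: 5 prostaglandin F2α methyl ester
Conditions: CH2N2, Et2O/MeOH, 0 °C
Reagents that add atoms: diazomethane C=[N+]=[N-]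
Why: Diazomethane esterification is selective for the carboxylic acid over the three alcohols and both alkenes, and it removes the carboxylate as a competing nucleophile (iodolactonisation) for step 4; no stereocentre is involved.

Step 4
Reactants: 5 prostaglandin F2α methyl ester
Product: 6 iodo ether methyl (5R,6R,13E,15S)-6,9α-epoxy-11α,15-dihydroxy-5-iodoprost-13-enoate
Conditions: I2 (1.1 equiv), NaHCO3, CH2Cl2/H2O, 0 °C
Reagents that add atoms: iodine II
Why: Iodoetherification: the iodonium ion of the 5Z-alkene is opened anti by the 9α-hydroxyl in a 5-exo closure to a cis-fused 2-oxabicyclo[3.3.0]octane, the C6 side chain taking the exo position so that the (5R,6R) isomer should predominate, while the 13,14-alkene is deactivated by its allylic hydroxyl and has no hydroxyl placed for a 5-exo closure; C5 and C6 lose their stereogenicity in step 5, so a minor (5S,6S) isomer can be carried through.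

Step 5
Reactants: 6 iodo ether methyl (5R,6R,13E,15S)-6,9α-epoxy-11α,15-dihydroxy-5-iodoprost-13-enoate
Product: 9 6-keto-prostaglandin F1α, via prostacyclin methyl ester 7 (not isolated), via prostacyclin sodium salt 8 (not isolated)
Conditions: NaOMe, MeOH, 50 °C; then aq. NaOH, rt; then aq. HCl to pH 3, 0 °C to rt
Reagents that add atoms: sodium hydroxide [Na+].[OH-]; water O
Why: Anti E2 dehydroiodination toward C6 should give the base-stable 5Z enol ether 7 (the forming double bond is conjugated with the ring oxygen), hydroxide then saponifies the methyl ester to 8, and on acidification the enol ether is protonated at C5, water adds to the C6 oxocarbenium ion and the hemiketal opens to the γ-hydroxy ketone, which removes the stereocentres at C5 and C6 and leaves C8, C9, C11, C12 and C15 untouched because the C9–O bond is never broken.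

**Compound list**

1 | arachidonic acid, (5Z,8Z,11Z,14Z)-icosa-5,8,11,14-tetraenoic acid | CCCCC/C=C\C/C=C\C/C=C\C/C=C\CCCC(=O)O | starting material
2 | prostaglandin G2, (5Z,13E,15S)-9α,11α-epidioxy-15-hydroperoxyprosta-5,13-dienoic acid | CCCCC[C@H](OO)/C=C/[C@@H]1[C@@H](C/C=C\CCCC(=O)O)[C@@H]2C[C@H]1OO2 | intermediate
3 | prostaglandin H2, (5Z,13E,15S)-9α,11α-epidioxy-15-hydroxyprosta-5,13-dienoic acid | CCCCC[C@H](O)/C=C/[C@@H]1[C@@H](C/C=C\CCCC(=O)O)[C@@H]2C[C@H]1OO2 | intermediate
4 | prostaglandin F2α, (5Z,13E,15S)-9α,11α,15-trihydroxyprosta-5,13-dienoic acid (8R,9S,11R,12R,15S) | CCCCC[C@H](O)/C=C/[C@@H]1[C@@H](C/C=C\CCCC(=O)O)[C@@H](O)C[C@H]1O | intermediate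
5 | prostaglandin F2α methyl ester | CCCCC[C@H](O)/C=C/[C@@H]1[C@@H](C/C=C\CCCC(=O)OC)[C@@H](O)C[C@H]1O | intermediate
6 | iodo ether, methyl (5R,6R,13E,15S)-6,9α-epoxy-11α,15-dihydroxy-5-iodoprost-13-enoate | CCCCC[C@H](O)/C=C/[C@@H]1[C@H]2C[C@H]([C@H](I)CCCC(=O)OC)O[C@H]2C[C@H]1O | intermediate
7 | prostacyclin methyl ester, methyl (5Z,13E,15S)-6,9α-epoxy-11α,15-dihydroxyprosta-5,13-dienoate | CCCCC[C@H](O)/C=C/[C@@H]1[C@H]2C/C(=C/CCCC(=O)OC)O[C@H]2C[C@H]1O | intermediate
8 | prostacyclin sodium salt, sodium (5Z,13E,15S)-6,9α-epoxy-11α,15-dihydroxyprosta-5,13-dienoate | CCCCC[C@H](O)/C=C/[C@@H]1[C@H]2C/C(=C/CCCC(=O)[O-])O[C@H]2C[C@H]1O.[Na+] | intermediate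
9 | 6-keto-prostaglandin F1α, (13E,15S)-9α,11α,15-trihydroxy-6-oxoprost-13-enoic acid | CCCCC[C@H](O)/C=C/[C@@H]1[C@@H](CC(=O)CCCCC(=O)O)[C@@H](O)C[C@H]1O | target

**Step count and risks**

Total step count: 5. Longest linear sequence: 5 steps (1 → 3 → 4 → 5 → 6 → 9).

Steps most likely to fail:

Step 1. The enzyme inactivates itself after a limited number of turnovers, and the endoperoxide can isomerise to β-hydroxy ketones or fragment during the cold acidic work-up and chromatography, so that little of it is recovered. The fallback sets out from 1 and does not isolate the endoperoxide. Compound 1 is incubated under O2 with sheep vesicular-gland microsomes, which carry the cyclooxygenase together with a glutathione-dependent prostaglandin E synthase, in the presence of glutathione and hydroquinone. Compounds 2 and 3 are passed in the flask and isomerised by the second enzyme to prostaglandin E2 F1, a β-hydroxy ketone that should tolerate extraction at pH 3 and chromatography. The C9 ketone of F1 is then reduced with LiBH(s-Bu)3 in THF at −78 °C; the bulky hydride should approach from the β face, anti to the C8 side chain, and give the 9α-alcohol. The fallback comes back to the route at 4.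

Step 2. The strained bridged peroxide may rearrange by Kornblum–DeLaMare-type loss of the C9 or C11 hydrogen, or be deoxygenated, faster than the phosphorane is hydrolysed to the diol. The fallback sets out from 3 and changes the fate of the endoperoxide. Compound 3 is incubated with prostacyclin synthase (a cytochrome P450-type isomerase of the CYP8A1 class that needs neither O2 nor NADPH) in sodium phosphate buffer at pH 7.5. This should convert 3 directly into prostacyclin, present as its sodium salt 8, and so comes back to the route at 8. Acidification to pH 3 as in the last stage of step 5 then gives 9. This bypasses steps 2 to 4 and makes no compound outside the list (entry F0).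

Step 4. The iodonium ion may be captured by water or bicarbonate, may form at the 13,14-alkene, or may be opened in a 6-endo sense, which would erode chemo- and regioselectivity. The fallback sets out from 5 and separates cyclisation from iodination. Compound 5 is treated with Hg(OAc)2 in dry THF at rt, where reversible mercuration should funnel the substrate through the intramolecular 5-exo anti alkoxymercuration to the organomercurial methyl (5R,6R,13E,15S)-5-(acetoxymercurio)-6,9α-epoxy-11α,15-dihydroxyprost-13-enoate F2. The C–Hg bond of F2 is then cleaved with I2 in CH2Cl2 (iododemercuration), and the fallback comes back to the route at 6. Any loss of configuration at C5 in this cleavage is harmless, because C5 and C6 lose their stereogenicity in step 5 and both enol ether geometries hydrolyse to the same ketone.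

**Further compounds**

F1 | step 1 | prostaglandin E2, (5Z,13E,15S)-11α,15-dihydroxy-9-oxoprosta-5,13-dienoic acid | CCCCC[C@H](O)/C=C/[C@@H]1[C@@H](C/C=C\CCCC(=O)O)C(=O)C[C@H]1O
F0 | step 2 | none | none
F2 | step 4 | methyl (5R,6R,13E,15S)-5-(acetoxymercurio)-6,9α-epoxy-11α,15-dihydroxyprost-13-enoate | CCCCC[C@H](O)/C=C/[C@@H]1[C@H]2C[C@H]([C@H]([Hg]OC(C)=O)CCCC(=O)OC)O[C@H]2C[C@H]1O
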